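**Strategy.** Everything rests on cutting the O1–C6 bond of the dihydropyran. The array O1–C2(quaternary)–C3(oxygenated)–C4–C5(ring A)–C6(ring B), with C6 at the ketone oxidation level, is what oxidative ring expansion of a 2-furyl tertiary carbinol leaves behind. One photooxygenation of carbinol 19, a 2,4,5-trisubstituted furan carrying ring A on C4 and the ortho-chlorinated ring B on C5, gives pyranone 22: O1–C6 and the C3 carbonyl form together and the preset C2 centre is untouched. Two reductions and loss of the C6 oxygen then give the C5=C6 enol ether, and the chlorine closes the oxepine last.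

Key step: step 10

Assumption: the antipode of the bis(sulfonamide) diol ligand in step 9 is taken to be the one that sends methyl to the Re face of ketone 18 (priority O > furyl > CH2), which gives the 2S carbinol; the sense of induction is to be checked on a simple 2-furyl alkyl ketone first.

Abbreviations: TIPS = triisopropylsilyl; ArA = 5-(3-methylbut-2-enyl)-2,4-bis(TIPS-oxy)phenyl (ring A); ArB = 2-chloro-4-(TIPS-oxy)phenyl (ring B). Pyran numbering O1, C2 to C6 is used from compound 22 on.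

Step 1
Reactants: 1 4,6-dibromobenzene-1,3-diol
Product: 2 1,5-dibromo-2,4-bis(TIPS-oxy)benzene
Conditions: TIPSCl, imidazole, DMF, 40 °C
Reagents that add atoms: chlorotriisopropylsilane (TIPSCl), CC(C)[Si](Cl)(C(C)C)C(C)C
Why: Imidazole-promoted silyl ether formation on both phenols, TIPS being chosen because aryl TIPS ethers should withstand the aqueous base of the two Suzuki couplings and the organometallic steps and still fall to fluoride at the end.

Step 2
Reactants: 2 1,5-dibromo-2,4-bis(TIPS-oxy)benzene; 3 1-bromo-3-methylbut-2-ene (prenyl bromide)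
Product: 6 1-bromo-5-(3-methylbut-2-enyl)-2,4-bis(TIPS-oxy)benzene, via aryllithium 4 (not isolated), via arylcopper 5 (not isolated)
Conditions: n-BuLi (1.05 equiv), THF, −78 °C; CuBr·SMe2, −78 to −40 °C; then 3, −40 to 0 °C
Reagents that add atoms: none
Why: Bromine–lithium exchange on one of two equivalent C–Br bonds (a second exchange on the electron-rich aryllithium is much slower), transmetalation to the arylcopper to suppress anionic O-to-C silyl migration, and SN2 allylation at the primary carbon of prenyl bromide, whose gem-dimethyl terminus disfavours the SN2′ mode.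

Step 3
Reactants: 6 1-bromo-5-(3-methylbut-2-enyl)-2,4-bis(TIPS-oxy)benzene
Product: 8 ArA pinacol boronate, 2-(ArA)-4,4,5,5-tetramethyl-1,3,2-dioxaborolane, via aryllithium 7 (not isolated)
Conditions: n-BuLi, THF, −78 °C; 2-isopropoxy-4,4,5,5-tetramethyl-1,3,2-dioxaborolane, −78 °C to rt; aq. NH4Cl
Reagents that add atoms: 2-isopropoxy-4,4,5,5-tetramethyl-1,3,2-dioxaborolane, CC(C)OB1OC(C)(C)C(C)(C)O1
Why: Bromine–lithium exchange at −78 °C and electrophilic borylation are faster than deprotonation of the benzylic-allylic CH2 or silyl migration and give the pinacol boronate directly.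

Step 4
Reactants: 9 4,5-dibromofuran-2-carboxylic acid
Product: 11 4,5-dibromo-N-methoxy-N-methylfuran-2-carboxamide, via acylimidazole 10 (not isolated)
Conditions: 1,1′-carbonyldiimidazole, CH2Cl2, rt; then MeNH(OMe)·HCl, rt
Reagents that add atoms: N,O-dimethylhydroxylamine hydrochloride, CNOC.Cl
Why: Acid activation as the acylimidazole and aminolysis (Weinreb amide formation) place on the furan a group that later stops Grignard addition at the ketone, so no lithiation of the assembled furan is needed.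

Step 5
Reactants: 11 4,5-dibromo-N-methoxy-N-methylfuran-2-carboxamide; 12 (2-chloro-4-hydroxyphenyl)boronic acid
Product: 13 4-bromo-5-(2-chloro-4-hydroxyphenyl)-N-methoxy-N-methylfuran-2-carboxamide
Conditions: Pd(PPh3)4 (3 mol%), Na2CO3, DME/H2O, 70 °C
Reagents that add atoms: none
Why: Regioselective Suzuki–Miyaura coupling, zerovalent palladium inserting into the C5–Br bond next to the ring oxygen and conjugated with the amide well before C4–Br, while the aryl C–Cl bond is inert to the triphenylphosphine catalyst.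

Step 6
Reactants: 13 4-bromo-5-(2-chloro-4-hydroxyphenyl)-N-methoxy-N-methylfuran-2-carboxamide
Product: 14 4-bromo-5-(ArB)-N-methoxy-N-methylfuran-2-carboxamide
Conditions: TIPSCl, imidazole, DMF, rt
Reagents that add atoms: chlorotriisopropylsilane (TIPSCl), CC(C)[Si](Cl)(C(C)C)C(C)C
Why: Silyl ether formation masks the phenol before the Grignard, zinc and singlet-oxygen steps, none of which tolerates a free phenol.

Step 7
Reactants: 14 4-bromo-5-(ArB)-N-methoxy-N-methylfuran-2-carboxamide; 8 ArA pinacol boronate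
Product: 15 4-(ArA)-5-(ArB)-N-methoxy-N-methylfuran-2-carboxamide
Conditions: PdCl2(dppf) (5 mol%), K3PO4, 1,4-dioxane/H2O (10:1), 90 °C
Reagents that add atoms: none
Why: Suzuki–Miyaura coupling of the remaining furyl C4–Br under a bisphosphine palladium catalyst that does not insert into the hindered aryl chloride, a small excess of boronate offsetting protodeboronation of the electron-rich arene.

Step 8
Reactants: 15 4-(ArA)-5-(ArB)-N-methoxy-N-methylfuran-2-carboxamide; 16 5-bromo-2-methylpent-2-ene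
Product: 18 1-[4-(ArA)-5-(ArB)furan-2-yl]-5-methylhex-4-en-1-one, via Grignard reagent 17 (not isolated)
Conditions: Mg, THF, rt (16 to 17); then 15, THF, −20 to 0 °C; aq. NH4Cl
Reagents that add atoms: none
Why: Weinreb ketone synthesis, the magnesium-chelated tetrahedral adduct collapsing to the ketone only on work-up so that no over-addition occurs.

Step 9
Reactants: 18 1-[4-(ArA)-5-(ArB)furan-2-yl]-5-methylhex-4-en-1-one
Product: 19 (2S)-2-[4-(ArA)-5-(ArB)furan-2-yl]-6-methylhept-5-en-2-ol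
Conditions: Ti(OiPr)4 (1.2 equiv), trans-cyclohexane-1,2-diamine bis(10-camphorsulfonamide) diol ligand (10 mol%), Me2Zn (3 equiv), toluene/hexane, rt
Reagents that add atoms: dimethylzinc, C[Zn]C
Why: Catalytic enantioselective alkylzinc addition to a ketone, the titanium bis(sulfonamide) catalyst distinguishing the flat 2-furyl group from the CH2 chain and delivering methyl to the Re face, which sets the carbinol centre (C2 of the later pyran) as S.

Step 10
Reactants: 19 (2S)-2-[4-(ArA)-5-(ArB)furan-2-yl]-6-methylhept-5-en-2-ol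
Product: 22 (2S)-6-(ArB)-6-hydroxy-2-methyl-2-(4-methylpent-3-enyl)-5-(ArA)-2H-pyran-3(6H)-one (C6 epimers), via endoperoxide 20 (not isolated), via enedione 21 (not isolated)
Conditions: O2, 5,10,15,20-tetraphenylporphyrin (1 mol%), visible light, CH2Cl2, −78 °C, irradiation stopped when 19 is consumed; then Me2S, −78 °C to rt
Reagents that add atoms: dioxygen, O=O
Why: Sensitised singlet oxygen adds [4+2] across C2 and C5 of the furan to give endoperoxide 20, which dimethyl sulfide deoxygenates to the Z-ene-1,4-dione 21. The tertiary hydroxyl of 21 then adds to the aryl ketone in a 6-exo-trig closure that makes the O1–C6 bond and the pyranone ring; the closest known reaction is the Achmatowicz rearrangement of furyl carbinols in its singlet-oxygen form. The ring oxygen O1 is the carbinol oxygen, so the hindered tertiary ether arises without substitution at the quaternary carbon and the C2 configuration from step 9 is retained. The only new stereocentre is the hemiketal carbon C6, which should form as an equilibrating epimer mixture under thermodynamic (anomeric) control and is erased in step 14. The step needs chemoselectivity for the furan over the two trisubstituted alkenes and the arenes: the electron-rich trisubstituted furan is a far better diene for singlet oxygen than the side-chain alkenes are ene partners, silylation protects the resorcinol ring from phenol-type oxidation, and low temperature with a limited light dose restrains ene hydroperoxidation. The Z geometry inherited from the furan holds hydroxyl and aryl ketone within reach, so ring closure should outpace alkene isomerisation.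

Step 11
Reactants: 22 (2S)-6-(ArB)-6-hydroxy-2-methyl-2-(4-methylpent-3-enyl)-5-(ArA)-2H-pyran-3(6H)-one
Product: 23 (2S)-6-(ArB)-6-methoxy-2-methyl-2-(4-methylpent-3-enyl)-5-(ArA)-2H-pyran-3(6H)-one (C6 epimers)
Conditions: MeOH/CH2Cl2, camphorsulfonic acid (10 mol%), 3 Å molecular sieves, 0 °C to rt; Et3N quench
Reagents that add atoms: methanol, CO
Why: Fischer-type ketalisation through the oxocarbenium ion stabilised by O1 and ring B locks the pyran ring, so that the reduced intermediates that follow cannot open to 1,4-dicarbonyl or hydroxy ketone forms that would cyclise back to furans.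

Step 12
Reactants: 23 (2S)-6-(ArB)-6-methoxy-2-methyl-2-(4-methylpent-3-enyl)-5-(ArA)-2H-pyran-3(6H)-one
Product: 24 (2S)-6-(ArB)-6-methoxy-2-methyl-2-(4-methylpent-3-enyl)-5-(ArA)oxan-3-one (mixture at C5 and C6)
Conditions: [(Ph3P)CuH]6 (0.5 equiv), H2O (3 equiv), degassed toluene/THF, rt
Reagents that add atoms: none
Why: Stryker conjugate reduction of the enone, hydride going to C5 and a proton from water to C4, leaves the isolated alkenes, the aryl chloride, the ketal and the silyl ethers alone, and the new C5 centre is erased in step 14.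

Step 13
Reactants: 24 (2S)-6-(ArB)-6-methoxy-2-methyl-2-(4-methylpent-3-enyl)-5-(ArA)oxan-3-one
Product: 25 (2S,3S)-6-(ArB)-6-methoxy-2-methyl-2-(4-methylpent-3-enyl)-5-(ArA)oxan-3-ol
Conditions: (R)-2-methyl-CBS-oxazaborolidine (30 mol%), catecholborane (2 equiv), toluene, −78 to −40 °C; MeOH, aq. NaHCO3
Reagents that add atoms: none
Why: Corey–Bakshi–Shibata reduction under reagent control, the (R)-oxazaborolidine binding the carbonyl on the side of the C4 methylene and away from quaternary C2 so that hydride adds to the face giving the 3S alcohol (hydroxyl cis to the 4-methylpent-3-enyl group), the same face that the weak bias of the larger C2 substituent favours, while catecholborane at low temperature spares the alkenes.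

Step 14
Reactants: 25 (2S,3S)-6-(ArB)-6-methoxy-2-methyl-2-(4-methylpent-3-enyl)-5-(ArA)oxan-3-ol
Product: 27 (2S,3S)-6-(ArB)-2-methyl-2-(4-methylpent-3-enyl)-5-(ArA)-3-(trimethylsilyloxy)-3,4-dihydro-2H-pyran, via silyl ether ketal 26 (not isolated)
Conditions: TMSOTf (3 equiv), iPr2NEt (6 equiv), CH2Cl2, −78 to 0 °C
Reagents that add atoms: trimethylsilyl trifluoromethanesulfonate, C[Si](C)(C)OS(=O)(=O)C(F)(F)F
Why: Gassman-type ketal-to-enol-ether elimination, in which the free hydroxyl is silylated first (blocking transannular ketal formation), TMSOTf ionises the methoxy ketal to the oxocarbenium ion and the amine removes the benzylic C5–H to give the tetrasubstituted C5=C6 enol ether without touching C2 or C3.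

Step 15
Reactants: 27 (2S,3S)-6-(ArB)-2-methyl-2-(4-methylpent-3-enyl)-5-(ArA)-3-(trimethylsilyloxy)-3,4-dihydro-2H-pyran
Product: 28 4-[(2S,3S)-6-(2-chloro-4-hydroxyphenyl)-3-hydroxy-2-methyl-2-(4-methylpent-3-enyl)-3,4-dihydro-2H-pyran-5-yl]-6-(3-methylbut-2-enyl)benzene-1,3-diol
Conditions: Bu4NF (5 equiv), THF, 0 °C; pH 7 phosphate buffer
Reagents that add atoms: none
Why: Fluoride-mediated desilylation removes the three aryl TIPS ethers and the trimethylsilyl ether under basic conditions, which avoid acid-triggered attack of the freed ring A phenol on C6 of the enol ether.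

Step 16
Reactants: 28 4-[(2S,3S)-6-(2-chloro-4-hydroxyphenyl)-3-hydroxy-2-methyl-2-(4-methylpent-3-enyl)-3,4-dihydro-2H-pyran-5-yl]-6-(3-methylbut-2-enyl)benzene-1,3-diol
Product: 29 target CNP0185870.1, the (2S,3S)-pyrano-fused dibenzo[b,f]oxepine triol
Conditions: Pd(OAc)2 (10 mol%), 2-di-tert-butylphosphino-2′,4′,6′-triisopropylbiphenyl (20 mol%), K3PO4, degassed toluene/1,4-dioxane, 100 °C, high dilution
Reagents that add atoms: none
Why: Intramolecular Buchwald–Hartwig aryl ether formation, zerovalent palladium with the bulky biarylphosphine inserting into the C–Cl bond of ring B and the ring A phenoxide at C2′, held cis across C5=C6, closing the seven-membered oxepine by reductive elimination, with dilution disfavouring intermolecular arylation of the other two phenols.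

**Compound list**

1 | 4,6-dibromobenzene-1,3-diol | Oc1cc(O)c(Br)cc1Br | starting material
2 | 1,5-dibromo-2,4-bis(triisopropylsilyloxy)benzene | CC(C)[Si](C(C)C)(C(C)C)Oc1cc(O[Si](C(C)C)(C(C)C)C(C)C)c(Br)cc1Br | intermediate
3 | 1-bromo-3-methylbut-2-ene | CC(C)=CCBr | starting material
4 | [5-bromo-2,4-bis(triisopropylsilyloxy)phenyl]lithium | [Li]c1cc(Br)c(O[Si](C(C)C)(C(C)C)C(C)C)cc1O[Si](C(C)C)(C(C)C)C(C)C | intermediate
5 | [5-bromo-2,4-bis(triisopropylsilyloxy)phenyl]copper | [Cu]c1cc(Br)c(O[Si](C(C)C)(C(C)C)C(C)C)cc1O[Si](C(C)C)(C(C)C)C(C)C | intermediate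
6 | 1-bromo-5-(3-methylbut-2-enyl)-2,4-bis(triisopropylsilyloxy)benzene | CC(C)=CCc1cc(Br)c(O[Si](C(C)C)(C(C)C)C(C)C)cc1O[Si](C(C)C)(C(C)C)C(C)C | intermediate
7 | [5-(3-methylbut-2-enyl)-2,4-bis(triisopropylsilyloxy)phenyl]lithium | [Li]c1cc(CC=C(C)C)c(O[Si](C(C)C)(C(C)C)C(C)C)cc1O[Si](C(C)C)(C(C)C)C(C)C | intermediate
8 | 2-[5-(3-methylbut-2-enyl)-2,4-bis(triisopropylsilyloxy)phenyl]-4,4,5,5-tetramethyl-1,3,2-dioxaborolane | CC(C)=CCc1cc(B2OC(C)(C)C(C)(C)O2)c(O[Si](C(C)C)(C(C)C)C(C)C)cc1O[Si](C(C)C)(C(C)C)C(C)C | intermediate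
9 | 4,5-dibromofuran-2-carboxylic acid | OC(=O)c1cc(Br)c(Br)o1 | starting material
10 | (4,5-dibromofuran-2-yl)(imidazol-1-yl)methanone | O=C(c1cc(Br)c(Br)o1)n1ccnc1 | intermediate
11 | 4,5-dibromo-N-methoxy-N-methylfuran-2-carboxamide | CON(C)C(=O)c1cc(Br)c(Br)o1 | intermediate
12 | (2-chloro-4-hydroxyphenyl)boronic acid | OB(O)c1ccc(O)cc1Cl | starting material
13 | 4-bromo-5-(2-chloro-4-hydroxyphenyl)-N-methoxy-N-methylfuran-2-carboxamide | CON(C)C(=O)c1cc(Br)c(-c2ccc(O)cc2Cl)o1 | intermediate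
14 | 4-bromo-5-[2-chloro-4-(triisopropylsilyloxy)phenyl]-N-methoxy-N-methylfuran-2-carboxamide | CON(C)C(=O)c1cc(Br)c(-c2ccc(O[Si](C(C)C)(C(C)C)C(C)C)cc2Cl)o1 | intermediate
15 | 5-[2-chloro-4-(triisopropylsilyloxy)phenyl]-N-methoxy-N-methyl-4-[5-(3-methylbut-2-enyl)-2,4-bis(triisopropylsilyloxy)phenyl]furan-2-carboxamide | CON(C)C(=O)c1cc(-c2cc(CC=C(C)C)c(O[Si](C(C)C)(C(C)C)C(C)C)cc2O[Si](C(C)C)(C(C)C)C(C)C)c(-c2ccc(O[Si](C(C)C)(C(C)C)C(C)C)cc2Cl)o1 | intermediate
16 | 5-bromo-2-methylpent-2-ene | CC(C)=CCCBr | starting material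
17 | (4-methylpent-3-enyl)magnesium bromide | CC(C)=CCC[Mg]Br | intermediate
18 | 1-{5-[2-chloro-4-(triisopropylsilyloxy)phenyl]-4-[5-(3-methylbut-2-enyl)-2,4-bis(triisopropylsilyloxy)phenyl]furan-2-yl}-5-methylhex-4-en-1-one | CC(C)=CCCC(=O)c1cc(-c2cc(CC=C(C)C)c(O[Si](C(C)C)(C(C)C)C(C)C)cc2O[Si](C(C)C)(C(C)C)C(C)C)c(-c2ccc(O[Si](C(C)C)(C(C)C)C(C)C)cc2Cl)o1 | intermediate
19 | (2S)-2-{5-[2-chloro-4-(triisopropylsilyloxy)phenyl]-4-[5-(3-methylbut-2-enyl)-2,4-bis(triisopropylsilyloxy)phenyl]furan-2-yl}-6-methylhept-5-en-2-ol (key-step precursor) | CC(C)=CCC[C@](C)(O)c1cc(-c2cc(CC=C(C)C)c(O[Si](C(C)C)(C(C)C)C(C)C)cc2O[Si](C(C)C)(C(C)C)C(C)C)c(-c2ccc(O[Si](C(C)C)(C(C)C)C(C)C)cc2Cl)o1 | intermediate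
20 | 1-[(2S)-2-hydroxy-6-methylhept-5-en-2-yl]-4-[2-chloro-4-(triisopropylsilyloxy)phenyl]-5-[5-(3-methylbut-2-enyl)-2,4-bis(triisopropylsilyloxy)phenyl]-2,3,7-trioxabicyclo[2.2.1]hept-5-ene (bridgehead epimers) | CC(C)=CCC[C@](C)(O)C12OOC(c3ccc(O[Si](C(C)C)(C(C)C)C(C)C)cc3Cl)(O1)C(c1cc(CC=C(C)C)c(O[Si](C(C)C)(C(C)C)C(C)C)cc1O[Si](C(C)C)(C(C)C)C(C)C)=C2 | intermediate
21 | (2Z,5S)-1-[2-chloro-4-(triisopropylsilyloxy)phenyl]-5-hydroxy-5,9-dimethyl-2-[5-(3-methylbut-2-enyl)-2,4-bis(triisopropylsilyloxy)phenyl]deca-2,8-diene-1,4-dione | CC(C)=CCC[C@](C)(O)C(=O)/C=C(/c1cc(CC=C(C)C)c(O[Si](C(C)C)(C(C)C)C(C)C)cc1O[Si](C(C)C)(C(C)C)C(C)C)C(=O)c1ccc(O[Si](C(C)C)(C(C)C)C(C)C)cc1Cl | intermediate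
22 | (2S)-6-[2-chloro-4-(triisopropylsilyloxy)phenyl]-6-hydroxy-2-methyl-2-(4-methylpent-3-enyl)-5-[5-(3-methylbut-2-enyl)-2,4-bis(triisopropylsilyloxy)phenyl]-2H-pyran-3(6H)-one, C6 epimers (key-step product) | CC(C)=CCC[C@]1(C)OC(O)(c2ccc(O[Si](C(C)C)(C(C)C)C(C)C)cc2Cl)C(=CC1=O)c1cc(CC=C(C)C)c(O[Si](C(C)C)(C(C)C)C(C)C)cc1O[Si](C(C)C)(C(C)C)C(C)C | intermediate
23 | (2S)-6-[2-chloro-4-(triisopropylsilyloxy)phenyl]-6-methoxy-2-methyl-2-(4-methylpent-3-enyl)-5-[5-(3-methylbut-2-enyl)-2,4-bis(triisopropylsilyloxy)phenyl]-2H-pyran-3(6H)-one, C6 epimers | CC(C)=CCC[C@]1(C)OC(OC)(c2ccc(O[Si](C(C)C)(C(C)C)C(C)C)cc2Cl)C(=CC1=O)c1cc(CC=C(C)C)c(O[Si](C(C)C)(C(C)C)C(C)C)cc1O[Si](C(C)C)(C(C)C)C(C)C | intermediate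
24 | (2S)-6-[2-chloro-4-(triisopropylsilyloxy)phenyl]-6-methoxy-2-methyl-2-(4-methylpent-3-enyl)-5-[5-(3-methylbut-2-enyl)-2,4-bis(triisopropylsilyloxy)phenyl]oxan-3-one, mixture at C5 and C6 | CC(C)=CCC[C@]1(C)OC(OC)(c2ccc(O[Si](C(C)C)(C(C)C)C(C)C)cc2Cl)C(CC1=O)c1cc(CC=C(C)C)c(O[Si](C(C)C)(C(C)C)C(C)C)cc1O[Si](C(C)C)(C(C)C)C(C)C | intermediate
25 | (2S,3S)-6-[2-chloro-4-(triisopropylsilyloxy)phenyl]-6-methoxy-2-methyl-2-(4-methylpent-3-enyl)-5-[5-(3-methylbut-2-enyl)-2,4-bis(triisopropylsilyloxy)phenyl]oxan-3-ol, mixture at C5 and C6 | CC(C)=CCC[C@]1(C)OC(OC)(c2ccc(O[Si](C(C)C)(C(C)C)C(C)C)cc2Cl)C(C[C@@H]1O)c1cc(CC=C(C)C)c(O[Si](C(C)C)(C(C)C)C(C)C)cc1O[Si](C(C)C)(C(C)C)C(C)C | intermediate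
26 | trimethylsilyl ether of 25 at the C3 oxygen | CC(C)=CCC[C@]1(C)OC(OC)(c2ccc(O[Si](C(C)C)(C(C)C)C(C)C)cc2Cl)C(C[C@@H]1O[Si](C)(C)C)c1cc(CC=C(C)C)c(O[Si](C(C)C)(C(C)C)C(C)C)cc1O[Si](C(C)C)(C(C)C)C(C)C | intermediate
27 | (2S,3S)-6-[2-chloro-4-(triisopropylsilyloxy)phenyl]-2-methyl-2-(4-methylpent-3-enyl)-5-[5-(3-methylbut-2-enyl)-2,4-bis(triisopropylsilyloxy)phenyl]-3-(trimethylsilyloxy)-3,4-dihydro-2H-pyran | CC(C)=CCC[C@]1(C)OC(c2ccc(O[Si](C(C)C)(C(C)C)C(C)C)cc2Cl)=C(C[C@@H]1O[Si](C)(C)C)c1cc(CC=C(C)C)c(O[Si](C(C)C)(C(C)C)C(C)C)cc1O[Si](C(C)C)(C(C)C)C(C)C | intermediate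
28 | 4-[(2S,3S)-6-(2-chloro-4-hydroxyphenyl)-3-hydroxy-2-methyl-2-(4-methylpent-3-enyl)-3,4-dihydro-2H-pyran-5-yl]-6-(3-methylbut-2-enyl)benzene-1,3-diol | CC(C)=CCC[C@]1(C)OC(c2ccc(O)cc2Cl)=C(C[C@@H]1O)c1cc(CC=C(C)C)c(O)cc1O | intermediate
29 | CNP0185870.1, (2S,3S) in pyran numbering: 2-methyl-2-(4-methylpent-3-enyl)-3-hydroxy-3,4-dihydro-2H-pyran fused at C5=C6 to a dibenzo[b,f]oxepine bearing two phenolic hydroxyls and one 3-methylbut-2-enyl group | CC(C)=CCC[C@]1(C)OC2=C(C[C@@H]1O)c1cc(CC=C(C)C)c(O)cc1Oc1cc(O)ccc12 | target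

**Totals**

Total step count: 16.
Longest linear sequence: 13 steps (steps 1–3 and 7–16, or steps 4–16).

**Steps most likely to fail**

Step 10. Singlet oxygen may also engage the two trisubstituted side-chain alkenes in ene hydroperoxidation, and keep doing so on the product, if the crowded furan reacts more slowly than expected. The fallback carries both side chains through the oxidation as terminal alkenes, which are poor ene partners, and builds the trisubstituted termini afterwards by cross-metathesis. It sets out from 2 through arylcopper 5, which is quenched with allyl bromide in place of 3 to give 1-bromo-5-(prop-2-enyl)-2,4-bis(triisopropylsilyloxy)benzene F1. Bromine–lithium exchange gives [5-(prop-2-enyl)-2,4-bis(triisopropylsilyloxy)phenyl]lithium F2, which is borylated as in step 3 to the allyl-substituted ring A pinacol boronate F3. Suzuki coupling with 14 as in step 7 gives the allyl-substituted Weinreb amide F4, commercial but-3-enylmagnesium bromide converts it into the pent-4-en-1-one F5, and the methyl addition of step 9 gives the (2S)-hex-5-en-2-ol carbinol F6. Photooxygenation and Me2S reduction as in step 10 should give the but-3-enyl allyl pyranone F7. Cross-metathesis of F7 with excess 2-methylbut-2-ene (second-generation Grubbs catalyst, CH2Cl2, 40 °C) turns both terminal alkenes into the 3-methylbut-2-enyl and 4-methylpent-3-enyl groups and comes back to the route at 22.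

Step 16. Oxidative addition into the hindered, electron-rich C–Cl bond may stall, the polyphenolate may tie up palladium, or hydrodechlorination and intermolecular O-arylation may take over. The fallback turns the chloride into a boron nucleophile and closes the ether oxidatively with copper (Chan–Lam–Evans coupling). It sets out from 27: Miyaura borylation of the aryl chloride (Pd2(dba)3, 2-dicyclohexylphosphino-2′,4′,6′-triisopropylbiphenyl, bis(pinacolato)diboron, KOAc, 1,4-dioxane, 100 °C) gives the ring B pinacol boronate F8. Bu4NF as in step 15 gives the desilylated boronate F9. Cu(OAc)2, pyridine, 4 Å molecular sieves, air, CH2Cl2 at room temperature then joins the ring A oxygen at C2′ to the boron-bearing carbon and comes back to the route at 29.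

Step 9. Methyl transfer from zinc to this electron-rich, enolisable furyl ketone may be slow, so that enolisation and aldol condensation compete, or the facial discrimination may be insufficient. The fallback gives up catalyst control and resolves. It sets out from 18: MeMgBr with anhydrous CeCl3 in THF at −78 °C (organocerium addition, which suppresses enolisation) gives the racemic carbinol, that is 19 together with its (2R)-enantiomer F10. Preparative chromatography on a chiral stationary phase removes F10 and comes back to the route at 19.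

**Further compounds**

F1 | step 10 | 1-bromo-5-(prop-2-enyl)-2,4-bis(triisopropylsilyloxy)benzene | C=CCc1cc(Br)c(O[Si](C(C)C)(C(C)C)C(C)C)cc1O[Si](C(C)C)(C(C)C)C(C)C
F2 | step 10 | [5-(prop-2-enyl)-2,4-bis(triisopropylsilyloxy)phenyl]lithium | [Li]c1cc(CC=C)c(O[Si](C(C)C)(C(C)C)C(C)C)cc1O[Si](C(C)C)(C(C)C)C(C)C
F3 | step 10 | 2-[5-(prop-2-enyl)-2,4-bis(triisopropylsilyloxy)phenyl]-4,4,5,5-tetramethyl-1,3,2-dioxaborolane | C=CCc1cc(B2OC(C)(C)C(C)(C)O2)c(O[Si](C(C)C)(C(C)C)C(C)C)cc1O[Si](C(C)C)(C(C)C)C(C)C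
F4 | step 10 | 5-[2-chloro-4-(triisopropylsilyloxy)phenyl]-N-methoxy-N-methyl-4-[5-(prop-2-enyl)-2,4-bis(triisopropylsilyloxy)phenyl]furan-2-carboxamide | CON(C)C(=O)c1cc(-c2cc(CC=C)c(O[Si](C(C)C)(C(C)C)C(C)C)cc2O[Si](C(C)C)(C(C)C)C(C)C)c(-c2ccc(O[Si](C(C)C)(C(C)C)C(C)C)cc2Cl)o1
F5 | step 10 | 1-{5-[2-chloro-4-(triisopropylsilyloxy)phenyl]-4-[5-(prop-2-enyl)-2,4-bis(triisopropylsilyloxy)phenyl]furan-2-yl}pent-4-en-1-one | C=CCCC(=O)c1cc(-c2cc(CC=C)c(O[Si](C(C)C)(C(C)C)C(C)C)cc2O[Si](C(C)C)(C(C)C)C(C)C)c(-c2ccc(O[Si](C(C)C)(C(C)C)C(C)C)cc2Cl)o1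
F6 | step 10 | (2S)-2-{5-[2-chloro-4-(triisopropylsilyloxy)phenyl]-4-[5-(prop-2-enyl)-2,4-bis(triisopropylsilyloxy)phenyl]furan-2-yl}hex-5-en-2-ol | C=CCC[C@](C)(O)c1cc(-c2cc(CC=C)c(O[Si](C(C)C)(C(C)C)C(C)C)cc2O[Si](C(C)C)(C(C)C)C(C)C)c(-c2ccc(O[Si](C(C)C)(C(C)C)C(C)C)cc2Cl)o1
F7 | step 10 | (2S)-2-(but-3-enyl)-6-[2-chloro-4-(triisopropylsilyloxy)phenyl]-6-hydroxy-2-methyl-5-[5-(prop-2-enyl)-2,4-bis(triisopropylsilyloxy)phenyl]-2H-pyran-3(6H)-one | C=CCC[C@]1(C)OC(O)(c2ccc(O[Si](C(C)C)(C(C)C)C(C)C)cc2Cl)C(=CC1=O)c1cc(CC=C)c(O[Si](C(C)C)(C(C)C)C(C)C)cc1O[Si](C(C)C)(C(C)C)C(C)C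
F8 | step 16 | (2S,3S)-2-methyl-2-(4-methylpent-3-enyl)-5-[5-(3-methylbut-2-enyl)-2,4-bis(triisopropylsilyloxy)phenyl]-6-[2-(4,4,5,5-tetramethyl-1,3,2-dioxaborolan-2-yl)-4-(triisopropylsilyloxy)phenyl]-3-(trimethylsilyloxy)-3,4-dihydro-2H-pyran | CC(C)=CCC[C@]1(C)OC(c2ccc(O[Si](C(C)C)(C(C)C)C(C)C)cc2B2OC(C)(C)C(C)(C)O2)=C(C[C@@H]1O[Si](C)(C)C)c1cc(CC=C(C)C)c(O[Si](C(C)C)(C(C)C)C(C)C)cc1O[Si](C(C)C)(C(C)C)C(C)C
F9 | step 16 | 4-{(2S,3S)-3-hydroxy-6-[4-hydroxy-2-(4,4,5,5-tetramethyl-1,3,2-dioxaborolan-2-yl)phenyl]-2-methyl-2-(4-methylpent-3-enyl)-3,4-dihydro-2H-pyran-5-yl}-6-(3-methylbut-2-enyl)benzene-1,3-diol | CC(C)=CCC[C@]1(C)OC(c2ccc(O)cc2B2OC(C)(C)C(C)(C)O2)=C(C[C@@H]1O)c1cc(CC=C(C)C)c(O)cc1O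
F10 | step 9 | (2R)-2-{5-[2-chloro-4-(triisopropylsilyloxy)phenyl]-4-[5-(3-methylbut-2-enyl)-2,4-bis(triisopropylsilyloxy)phenyl]furan-2-yl}-6-methylhept-5-en-2-ol | CC(C)=CCC[C@@](C)(O)c1cc(-c2cc(CC=C(C)C)c(O[Si](C(C)C)(C(C)C)C(C)C)cc2O[Si](C(C)C)(C(C)C)C(C)C)c(-c2ccc(O[Si](C(C)C)(C(C)C)C(C)C)cc2Cl)o1
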